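The C3 ketone and the C8=C9 enol-lactone alkene of the ten-membered ring (germacrane numbering) stand 1,5 to each other through C1–C10, with quaternary C10 between C9 and C1. The route therefore disconnects C1–C10 and reconnects C3–C8. Heating a butenolide-fused cyclohexane with a C3 vinyl/silyloxy pair and a C8 (E)-2-(4-methoxybenzyloxy)prop-1-enyl arm should, in one operation, expand the six-membered ring to the ten-membered ring, create the Z-ylidene butenolide, deliver the C3 ketone as its silyl enol ether and set C10. The precursor is built from (S)-carvone; oxidative removal of the benzyl ether finishes the synthesis.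

Key step: step 16

Remark 1 (numbering): germacrane locants are used for every intermediate (C1–C10 ring; C11, C12, C13 the lactone α-carbon, carbonyl and acetoxymethyl carbon); β is the ring face of the C3 and C8 oxygens, α the face of the vinyl and propynyl/propenyl groups.
Remark 2 (silyl group): the C3 oxygen carries triethylsilyl instead of trimethylsilyl, because the ether must survive eleven steps and the sigmatropic shift is indifferent to the silyl group; the enol silyl ether is cleaved with buffered fluoride.
Remark 3 (order of events): vinyl is added to C3 before propynyl to C8 so that both additions follow the intrinsic facial preference of the chair; all electrophilic oxidations precede the enol ether; no organometallic reagent is used once the esters are in place.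

Step 1
Reactants: 1 (S)-(+)-carvone
Product: 2 (2S,5S)-trans-dihydrocarvone (C4 β-methyl and C7 α-isopropenyl both equatorial)
Conditions: LiBH(s-Bu)3, THF, −78 °C; aq NH4Cl
Reagents that add atoms: none
Why: Conjugate hydride reduction of the β-unsubstituted enone, followed by axial protonation of the enolate, should place the C4 methyl equatorial and trans to the isopropenyl group (4S); the minor cis epimer can be removed or equilibrated with base.

Step 2
Reactants: 2 (2S,5S)-trans-dihydrocarvone; 3 3-phenyl-2-(phenylsulfonyl)oxaziridine
Product: 4 (2R,3R,6S)-2-hydroxy-6-methyl-3-(prop-1-en-2-yl)cyclohexan-1-one (C8 β-OH, equatorial)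
Conditions: LiN(i-Pr)2, THF, −78 °C; then 3, −78 °C; aq NH4Cl
Reagents that add atoms: 3-phenyl-2-(phenylsulfonyl)oxaziridine, O=S(=O)(c1ccccc1)N1OC1c1ccccc1
Why: Kinetic deprotonation on the unsubstituted α-side and electrophilic enolate hydroxylation by the N-sulfonyloxaziridine should place oxygen on C8 trans to the neighbouring isopropenyl group; this centre only steers step 3 and is oxidised in step 4.

Step 3
Reactants: 4 C8 β-hydroxy ketone; 5 vinylmagnesium bromide
Product: 6 (1S,2R,3R,6S)-1-ethenyl-6-methyl-3-(prop-1-en-2-yl)cyclohexane-1,2-diol (C3 β-OH axial, α-vinyl equatorial)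
Conditions: THF, −78 to 0 °C (3 equiv of 5); aq NH4Cl
Reagents that add atoms: vinylmagnesium bromide, C=C[Mg]Br
Why: Grignard 1,2-addition to the magnesium-chelated α-alkoxido ketone, which has equatorial groups on both α-carbons, should occur from the equatorial side, so the new C3 hydroxyl is axial and cis to the C4 methyl (3S of the later numbering).

Step 4
Reactants: 6 vinyl diol
Product: 7 α-ketol (C8 ketone; C3 β-OH/α-vinyl; C4 β-methyl; C7 α-isopropenyl)
Conditions: (COCl)2, DMSO, CH2Cl2, −78 °C; Et3N, −78 to 0 °C
Reagents that add atoms: none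
Why: Swern oxidation converts only the secondary C8 alcohol, the tertiary C3 alcohol being inert, and the low temperature limits α-ketol shift.

Step 5
Reactants: 7 α-ketol; 8 triethylsilyl trifluoromethanesulfonate
Product: 9 triethylsilyl ether of 7
Conditions: 2,6-lutidine, CH2Cl2, −78 to −20 °C
Reagents that add atoms: triethylsilyl trifluoromethanesulfonate, CC[Si](CC)(CC)OS(=O)(=O)C(F)(F)F
Why: Silylation of the hindered tertiary alcohol with a silyl triflate and a hindered pyridine base gives an ether that blocks α-ketol chemistry and later makes the C3 oxygen a non-chelating axial group.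

Step 6
Reactants: 9 silylated β,γ-unsaturated ketone
Product: 10 conjugated enone (C7 isopropylidene; C3 β-OSiEt3/α-vinyl; C4 β-methyl)
Conditions: DBU, toluene, 25 to 60 °C
Reagents that add atoms: none
Why: Base-mediated isomerisation through the dienolate (C7 is the only enolisable position) should move the alkene into conjugation, as in isopulegone to pulegone, and erases the C7 stereocentre after it has controlled C4, C8 and C3.

Step 7
Reactants: 10 conjugated enone; 11 1-propynylmagnesium bromide
Product: 12 tertiary propargylic alcohol (C8 β-OH equatorial, α-prop-1-ynyl axial)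
Conditions: CeCl3, THF, −78 to 0 °C; aq NH4Cl
Reagents that add atoms: 1-propynylmagnesium bromide, CC#C[Mg]Br
Why: Organocerium 1,2-addition to the hindered, non-enolisable enone should bring the slim alkynyl group in axially and anti to the axial C3 silyloxy group (steric, polar and intrinsic axial preferences agree), which makes the two ring oxygens cis and the two unsaturated arms cis (8R of the later numbering).

Step 8
Reactants: 12 tertiary propargylic alcohol; 13 ozone
Product: 14 α-hydroxy ketone (C7 ketone; C8 β-OH/α-propynyl)
Conditions: O3, CH2Cl2/MeOH, NaHCO3, Sudan Red 7B, −78 °C; then Me2S, −78 to 25 °C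
Reagents that add atoms: ozone, [O-][O+]=O
Why: Ozonolysis with reductive work-up should cleave the electron-rich tetrasubstituted isopropylidene alkene well before the allylically oxygenated monosubstituted vinyl group or the alkyne when ozone is titrated against the dye.

Step 9
Reactants: 14 α-hydroxy ketone; 15 (triphenylphosphoranylidene)ketene
Product: 16 bicyclic butenolide (8,12-lactone, C7=C11 with C11–H; C8 α-propynyl)
Conditions: toluene, 100 °C
Reagents that add atoms: (triphenylphosphoranylidene)ketene, O=C=C=P(c1ccccc1)(c1ccccc1)c1ccccc1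
Why: Addition of the tertiary alcohol to the cumulated ylide gives an ester-stabilised phosphorane that closes on the adjacent C7 ketone by intramolecular Wittig reaction, so the lactone carbonyl is necessarily cis to C8.

Step 10
Reactants: 16 bicyclic butenolide; 17 formaldehyde
Product: 18 11-(hydroxymethyl)-6-ene lactone (C6=C7; C11 α-CH2OH)
Conditions: LiN(i-Pr)2, THF, −78 °C; CH2O (gas from paraformaldehyde), −78 °C; AcOH
Reagents that add atoms: formaldehyde, C=O
Why: γ-Deprotonation at C6 gives the lithium dienolate, which should undergo aldol addition to formaldehyde at the α-carbon C11 (deconjugative α-hydroxymethylation), on the face away from the silyloxy-shielded β side; the C11 centre is erased in step 11.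

Step 11
Reactants: 18 11-(hydroxymethyl)-6-ene lactone; 19 tert-butyl hydroperoxide
Product: 21 6α,13-dihydroxy butenolide (6S), via α-epoxide 20 (not isolated)
Conditions: VO(acac)2 (5 mol %), CH2Cl2, 0 to 25 °C; then Me2S, DBU, 25 °C
Reagents that add atoms: tert-butyl hydroperoxide, CC(C)(C)OO
Why: Hydroxyl-directed vanadium-catalysed epoxidation should deliver oxygen to C6=C7 on the face of the homoallylic CH2OH (α), leaving vinyl and alkyne untouched, and DBU then removes the acidic C11 proton and opens the epoxide by E1cB to restore the C7=C11 butenolide with the C6 hydroxyl α (6S).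

Step 12
Reactants: 21 6α,13-dihydroxy butenolide; 22 acetic anhydride
Product: 23 13-acetate with free 6α-hydroxyl
Conditions: Ac2O (1.05 equiv), pyridine, CH2Cl2, −20 °C
Reagents that add atoms: acetic anhydride, CC(=O)OC(C)=O
Why: Acylation of the unhindered primary allylic alcohol should be much faster at low temperature than that of the axial secondary C6 alcohol.

Step 13
Reactants: 23 13-acetate with free 6α-hydroxyl; 24 3-methylbut-2-enoic acid
Product: 25 6β-(3-methylbut-2-enoate) 13-acetate alkyne (6R)
Conditions: PPh3, DIAD, toluene, 0 to 25 °C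
Reagents that add atoms: 3-methylbut-2-enoic acid, CC(C)=CC(=O)O
Why: Mitsunobu esterification should displace the axial oxyphosphonium group by SN2, inverting C6 to the equatorial 6R ester, while the electron-poor butenolide disfavours ionisation and allylic transposition.

Step 14
Reactants: 25 6β-ester alkyne; 26 catecholborane; 27 pinacol
Product: 29 alkenyl pinacol boronate (boron on C10 trans to C8), via catechol boronate 28 (not isolated)
Conditions: catecholborane (neat), 70 °C; then pinacol, THF, 25 °C
Reagents that add atoms: catecholborane, B1Oc2ccccc2O1; pinacol, CC(C)(O)C(C)(C)O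
Why: Uncatalysed syn-hydroboration with catecholborane is faster for alkynes than for terminal alkenes, tolerates esters, and should place boron on the methyl-bearing carbon away from quaternary C8; diol exchange with pinacol then gives the stable boronate of fixed geometry.

Step 15
Reactants: 29 alkenyl pinacol boronate; 30 4-methoxybenzyl alcohol
Product: 31 Cope precursor, (3S,4S,6R,8R) butenolide with C3 triethylsilyloxy/vinyl and C8 (E)-2-(4-methoxybenzyloxy)prop-1-enyl
Conditions: Cu(OAc)2 (2 equiv), Et3N, 4 Å MS, 30/CH2Cl2, air, 25 °C
Reagents that add atoms: 4-methoxybenzyl alcohol, COc1ccc(CO)cc1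
Why: Chan–Lam-type oxidative coupling of the alkenyl boronate with the alcohol on divalent copper should form the C10–O bond with retention of alkene geometry, giving the E enol ether under mild basic conditions that spare the esters and the silyl ether.

Step 16
Reactants: 31 Cope precursor
Product: 33 10-O-(4-methoxybenzyl) target (4S,6R,10R; 8Z), via silyl enol ether 32 (not isolated)
Conditions: toluene (0.01 M), i-Pr2NEt, sealed silylated tube, 175 °C; then Bu4NF, AcOH, THF, 0 °C
Reagents that add atoms: none
Why: A concerted [3,3]-sigmatropic shift of the 1,5-diene C1=C2–C3–C8–C9=C10 should form C1–C10 as C3–C8 breaks, and buffered fluoride then converts the C2=C3 silyl enol ether into the C3 ketone. The closest known reaction is the thermal oxy-Cope (siloxy-Cope) ring expansion of cis-1,2-dialkenylcyclohexanols to (E)-cyclodec-5-enones. The ten-membered ring is closed by six-to-ten ring expansion through a six-centre chair transition state, not by end-to-end cyclisation. C10 (R) follows from chirality transfer from C3 (S) and C8 (R) through that chair, in which the E enol ether holds its oxygen pseudo-equatorial and the methyl pseudo-axial. The step needs the chair in which the propenyl arm is axial (C7 and C10 then end trans on C8=C9, the Z-ylidene lactone) and must outrun a shift through C7=C11 and ionisation at C8. The planar butenolide locks the lactone oxygen equatorial and the arm axial, the vinyl group is anti to C7 in that conformer so the alternative shift has no reactive geometry, and a dilute amine-buffered hydrocarbon medium disfavours ionisation.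

Step 17
Reactants: 33 10-O-(4-methoxybenzyl) target
Product: 34 CNP0186726.1 (target)
Conditions: DDQ, CH2Cl2/pH 7 buffer, 0 °C
Reagents that add atoms: none
Why: Oxidative cleavage of the 4-methoxybenzyl ether by DDQ, through the benzylic oxocarbenium ion and its hydrolysis, should free the tertiary C10 alcohol while the electron-poor dienyl lactone, the esters and the ketone stay untouched.

Compound list
1 | (S)-(+)-carvone, (5S)-2-methyl-5-(prop-1-en-2-yl)cyclohex-2-en-1-one | CC1=CC[C@@H](CC1=O)C(C)=C | starting material
2 | (2S,5S)-2-methyl-5-(prop-1-en-2-yl)cyclohexan-1-one (trans-dihydrocarvone) | C[C@H]1CC[C@H](C(C)=C)CC1=O | intermediate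
3 | 3-phenyl-2-(phenylsulfonyl)oxaziridine (racemic) | O=S(=O)(c1ccccc1)N1OC1c1ccccc1 | starting material
4 | (2R,3R,6S)-2-hydroxy-6-methyl-3-(prop-1-en-2-yl)cyclohexan-1-one | C[C@H]1CC[C@H](C(C)=C)[C@@H](O)C1=O | intermediate
5 | vinylmagnesium bromide | C=C[Mg]Br | starting material
6 | (1S,2R,3R,6S)-1-ethenyl-6-methyl-3-(prop-1-en-2-yl)cyclohexane-1,2-diol | C[C@H]1CC[C@H](C(C)=C)[C@@H](O)[C@]1(O)C=C | intermediate
7 | 2-ethenyl-2-hydroxy-3-methyl-6-(prop-1-en-2-yl)cyclohexan-1-one (C3 β-OH/α-vinyl, C4 β-methyl, C7 α-isopropenyl) | C[C@H]1CC[C@H](C(C)=C)C(=O)[C@]1(O)C=C | intermediate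
8 | triethylsilyl trifluoromethanesulfonate | CC[Si](CC)(CC)OS(=O)(=O)C(F)(F)F | starting material
9 | triethylsilyl ether of 7 | C[C@H]1CC[C@H](C(C)=C)C(=O)[C@]1(O[Si](CC)(CC)CC)C=C | intermediate
10 | 2-ethenyl-3-methyl-6-(propan-2-ylidene)-2-(triethylsilyloxy)cyclohexan-1-one (C3 β-OSiEt3/α-vinyl, C4 β-methyl) | C[C@H]1CCC(=C(C)C)C(=O)[C@]1(O[Si](CC)(CC)CC)C=C | intermediate
11 | 1-propynylmagnesium bromide | CC#C[Mg]Br | starting material
12 | tertiary alcohol: C8 β-OH/α-prop-1-ynyl, C7 isopropylidene, C3 β-OSiEt3/α-vinyl, C4 β-methyl | C[C@H]1CCC(=C(C)C)[C@](O)(C#CC)[C@]1(O[Si](CC)(CC)CC)C=C | intermediate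
13 | ozone | [O-][O+]=O | starting material
14 | α-hydroxy ketone: C7 ketone, C8 β-OH/α-prop-1-ynyl, C3 β-OSiEt3/α-vinyl, C4 β-methyl | C[C@H]1CCC(=O)[C@](O)(C#CC)[C@]1(O[Si](CC)(CC)CC)C=C | intermediate
15 | (triphenylphosphoranylidene)ketene | O=C=C=P(c1ccccc1)(c1ccccc1)c1ccccc1 | starting material
16 | bicyclic butenolide: 8,12-lactone, C7=C11 (C11–H), C8 α-prop-1-ynyl, C3 β-OSiEt3/α-vinyl, C4 β-methyl | C[C@H]1CCC2=CC(=O)O[C@@]2(C#CC)[C@]1(O[Si](CC)(CC)CC)C=C | intermediate
17 | formaldehyde | C=O | starting material
18 | 11-(hydroxymethyl)-6-ene lactone: C6=C7, C11 α-CH2OH, otherwise as 16 | C[C@H]1CC=C2[C@H](CO)C(=O)O[C@@]2(C#CC)[C@]1(O[Si](CC)(CC)CC)C=C | intermediate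
19 | tert-butyl hydroperoxide | CC(C)(C)OO | starting material
20 | 6α,7α-epoxide of 18 | C[C@H]1C[C@@H]2O[C@@]23[C@H](CO)C(=O)O[C@@]3(C#CC)[C@]1(O[Si](CC)(CC)CC)C=C | intermediate
21 | 6α,13-dihydroxy butenolide (6S): C7=C11, C11–CH2OH, C6 α-OH | C[C@H]1C[C@H](O)C2=C(CO)C(=O)O[C@@]2(C#CC)[C@]1(O[Si](CC)(CC)CC)C=C | intermediate
22 | acetic anhydride | CC(=O)OC(C)=O | starting material
23 | 13-acetate of 21 (free 6α-OH, 6S) | C[C@H]1C[C@H](O)C2=C(COC(C)=O)C(=O)O[C@@]2(C#CC)[C@]1(O[Si](CC)(CC)CC)C=C | intermediate
24 | 3-methylbut-2-enoic acid | CC(C)=CC(=O)O | starting material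
25 | 6β-(3-methylbut-2-enoate) 13-acetate (6R) with C8 α-prop-1-ynyl | C[C@H]1C[C@@H](OC(=O)C=C(C)C)C2=C(COC(C)=O)C(=O)O[C@@]2(C#CC)[C@]1(O[Si](CC)(CC)CC)C=C | intermediate
26 | catecholborane | B1Oc2ccccc2O1 | starting material
27 | pinacol | CC(C)(O)C(C)(C)O | starting material
28 | alkenyl catechol boronate: C8–CH=C(CH3)–B(catecholate), boron trans to C8 | C[C@H]1C[C@@H](OC(=O)C=C(C)C)C2=C(COC(C)=O)C(=O)O[C@@]2(/C=C(\C)B3Oc4ccccc4O3)[C@]1(O[Si](CC)(CC)CC)C=C | intermediate
29 | alkenyl pinacol boronate: C8–CH=C(CH3)–Bpin, boron trans to C8 | C[C@H]1C[C@@H](OC(=O)C=C(C)C)C2=C(COC(C)=O)C(=O)O[C@@]2(/C=C(\C)B3OC(C)(C)C(C)(C)O3)[C@]1(O[Si](CC)(CC)CC)C=C | intermediate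
30 | 4-methoxybenzyl alcohol | COc1ccc(CO)cc1 | starting material
31 | Cope precursor: (3S,4S,6R,8R) butenolide, C3 triethylsilyloxy/vinyl, C8 (E)-2-(4-methoxybenzyloxy)prop-1-enyl, C6 3-methylbut-2-enoate, C13 acetate | CC(=O)OCC1=C2[C@H](OC(=O)C=C(C)C)C[C@H](C)[C@@](O[Si](CC)(CC)CC)(C=C)[C@]2(/C=C(\C)OCc3ccc(OC)cc3)OC1=O | intermediate
32 | ring-expanded C2=C3 triethylsilyl enol ether of 33 | CC(=O)OCC1=C2/C(=C/[C@](C)(OCc3ccc(OC)cc3)C/C=C(/O[Si](CC)(CC)CC)[C@@H](C)C[C@H]2OC(=O)C=C(C)C)OC1=O | intermediate
33 | 10-O-(4-methoxybenzyl) target (4S,6R,10R; 8Z) | CC(=O)OCC1=C2/C(=C/[C@](C)(OCc3ccc(OC)cc3)CCC(=O)[C@@H](C)C[C@H]2OC(=O)C=C(C)C)OC1=O | intermediate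
34 | CNP0186726.1 (4S,6R,10R; 8Z) | CC(=O)OCC1=C2/C(=C/[C@](C)(O)CCC(=O)[C@@H](C)C[C@H]2OC(=O)C=C(C)C)OC1=O | target

Total step count: 17. Longest linear sequence: 17 steps, from (S)-carvone 1 to 34; every other input is a commercial reagent.

Steps most likely to fail

Step 16. Once the enol ether is in place the tertiary, doubly allylic C8–O bond is a vinylogous acylal, so ionisation at C8 or loss of the acid-labile enol ether may outrun the sigmatropic shift. The fallback sets out from boronate 29 and runs the same thermal shift with boron in place of the ether oxygen, so that no donor assists ionisation. Heating in toluene at 175 °C should give, through the same chair with boron pseudo-equatorial, the ring-expanded tertiary allylboronate silyl enol ether F1. NaBO3·4H2O in THF/water should then oxidise the C–B bond with retention to the C10 alcohol silyl enol ether F2. Bu4NF/AcOH cleaves the enol ether and the fallback comes back to the route at target 34, bypassing 31 to 33.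

Step 14. The C3 vinyl group may be hydroborated competitively while the hindered alkyne reacts slowly. The fallback sets out from 25 and uses copper-catalysed borylcupration and protonation (CuCl, Xantphos, catalytic NaOt-Bu, B2pin2, MeOH, THF, 25 °C). This reaction ignores unactivated alkenes and is known to add syn with boron distal to a propargylic oxygen. Excess methanol is used so that protonation of the alkenylcopper outruns β-elimination of the lactone carboxylate. It comes back to the route at 29 and makes no new compound (F0).

Step 11. Facial selectivity in the directed epoxidation, which fixes C6, may be poor, and the inversion in step 13 may be eroded by retention or elimination. The fallback sets out from 23, as either C6 epimer or a mixture. Dess–Martin oxidation should give the C6 ketone F3. NaBH4/CeCl3 in MeOH at −78 °C should then add hydride axially to give the equatorial 6β (6R) alcohol F4. Steglich esterification with 24 (EDC, DMAP) proceeds with retention and comes back to the route at 25.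

Further compounds
F1 | step 16 | ring-expanded C10 pinacol boronate, C2=C3 triethylsilyl enol ether | CC(=O)OCC1=C2/C(=C/[C@](C)(B3OC(C)(C)C(C)(C)O3)C/C=C(/O[Si](CC)(CC)CC)[C@@H](C)C[C@H]2OC(=O)C=C(C)C)OC1=O
F2 | step 16 | C10 alcohol, C2=C3 triethylsilyl enol ether | CC(=O)OCC1=C2/C(=C/[C@](C)(O)C/C=C(/O[Si](CC)(CC)CC)[C@@H](C)C[C@H]2OC(=O)C=C(C)C)OC1=O
F0 | step 14 | none | none
F3 | step 11 | C6 ketone of 23 | C[C@H]1CC(=O)C2=C(COC(C)=O)C(=O)O[C@@]2(C#CC)[C@]1(O[Si](CC)(CC)CC)C=C
F4 | step 11 | 6β-alcohol (6R) epimer of 23 | C[C@H]1C[C@@H](O)C2=C(COC(C)=O)C(=O)O[C@@]2(C#CC)[C@]1(O[Si](CC)(CC)CC)C=C
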